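Readings and results were computed for substances that don't exist, and the scatter is random.

Time is read here as dose: starting concentration times loading times time. The alpha run at 80.0 min has a dose of 0.00967 M·min and shows 42.2 % of target, and the zeta run at 25.0 min has 0.0104 M·min and shows 45.0 %, so these two readings, far apart on the clock, differ by 2.8 percentage points.

| setting | alpha | beta | delta | zeta | Wednesday's | Sunday's | Monday's | Tuesday's |
|---|---|---|---|---|---|---|---|---|
| starting material | 0.039 M | 0.12 M | 0.38 M | 0.13 M | 0.40 M | 0.13 M | 0.40 M | 0.040 M |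
| catalyst | 0.31 mol% | 0.31 mol% | 0.31 mol% | 0.32 mol% | 0.31 mol% | 0.31 mol% | 1 mol% | 0.2 mol% |
| remark | run made earlier | run made earlier | run made earlier | run made earlier |  |  |  |  |
| time |  |  |  |  | 2.0 h | 2.0 h | 2.0 h | 2.0 h |

| run | time / min | target / % | starting material / % |
|---|---|---|---|
| alpha | 15.0 | 13.3 | 82.4 |
| alpha | 30.0 | 25.6 | 71.0 |
| alpha | 50.0 | 33.5 | 62.9 |
| alpha | 60.0 | 38.4 | 58.1 |
| alpha | 80.0 | 42.2 | 52.4 |
| beta | 8.00 | 22.7 | 74.0 |
| beta | 20.0 | 40.5 | 57.0 |
| beta | 40.0 | 49.1 | 45.8 |
| beta | 60.0 | 51.1 | 43.7 |
| beta | 80.0 | 50.7 | 43.0 |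
| delta | 15.0 | 50.4 | 45.7 |
| delta | 30.0 | 48.8 | 41.3 |
| delta | 50.0 | 48.1 | 39.1 |
| delta | 60.0 | 47.8 | 38.5 |
| delta | 80.0 | 47.0 | 36.4 |
| zeta | 6.00 | 19.0 | 76.4 |
| zeta | 12.0 | 31.5 | 66.4 |
| zeta | 25.0 | 45.0 | 53.0 |
| zeta | 40.0 | 48.3 | 45.5 |
| zeta | 80.0 | 49.3 | 40.7 |

(scatter of a reading: 1 percentage point)

- the earlier runs were read with a standard deviation of 1 percentage point
- in a conversion other conformer counts as not yet reacted

1. the flasks by amount of target, in percent of the starting material charged, highest first, at 2.0 h (Wednesday's / Sunday's / Monday's / Tuesday's)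
2. the same order at 12 min (Wednesday's / Sunday's / Monday's / Tuesday's)
3. the amount of target, in percent of the starting material charged of the flask you put first, at 2.0 h
4. the amount of target, in percent of the starting material charged of the flask you put last, at 2.0 h

In the delta run the sum of target and starting material reads 83.4 % at 80.0 min, and target makes up 56.4 % of that sum. The logarithm of that fall, divided by the run's dose of 0.0942 M·min, gives a reading of 1.93 M⁻¹ min⁻¹. This is the drain per dose, a pseudo-first-order constant for the sum once it is multiplied by catalyst concentration.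

Monday's reaches a dose of 0.480 M·min at 2.0 h, more than the delta run's, so its target at that time should stand below the 47.0 % read there, the top of the bracket. For the low end of the bracket, the drain per dose is held at its delta value, although Monday's has a higher catalyst concentration, so this end is an estimate and not a proven limit. This gives a low end of 22.4 %. The same reckoning gives Sunday's 51.3 % and Wednesday's 42.3 %, while Tuesday's dose of 0.00960 M·min is close to alpha's last.

The forecast gives Sunday's > Wednesday's > Tuesday's > Monday's at 2.0 h and Wednesday's > Monday's > Sunday's > Tuesday's at 12 min, with 49 % (47 % to 51 %) for Sunday's and 37 % (29 % to 43 %) for Monday's, called an "uncertain extrapolation". The forecast for Monday's lies inside the bracket, above its low end.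

The flasks give Sunday's > Tuesday's > Wednesday's > Monday's at 2.0 h and Monday's > Wednesday's > Sunday's > Tuesday's at 12 min, with 49.2 % for Sunday's and 25.8 % for Monday's, which is inside the bracket and 3.4 points above its low end.

    starting material ⇌ other conformer (K = 0.0200, k = 0.0640 min⁻¹)
    starting material + catalyst ⇌ catalyst + target (K = 1.20, k = 97.0 M⁻¹ min⁻¹)
    catalyst + other conformer → catalyst + isomer of the product (k = 220 M⁻¹ min⁻¹)

In Monday's the other conformer falls back at 3.20 min⁻¹ and goes on to the isomer of the product at 0.880 min⁻¹, a ratio of 3.64, against 36 in Sunday's at 0.144 h. Monday's result corresponds to an average drain per dose of 1.63 M⁻¹ min⁻¹, below the 1.93 M⁻¹ min⁻¹ read from the delta run. The neighbour flask, Sunday's recipe at 0.52 M, has a dose of 0.193 M·min, for which the drain per dose gives 38.9 %, and its target stands at 38.4 %.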